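**Retrosynthetic overview**
- Feature: the indane is numbered C1 = CH(aryl), C2 = C(=CMe2), C3 = CH2, C6–OH, C7–CHO. The ring-fusion carbon C7a lies between C7 and C3a. Before ring closure it holds the only C–H ortho to the formyl carbon, because C6 is oxygenated. The formyl group, as an imine, can therefore guide a metal into exactly that bond.
- Last skeletal cut: C7a–C1 of the cyclopentane ring. This retro 1,4-hydroarylation opens to a 1-aryl-2-benzyl-3-methylbuta-1,3-diene that carries the O-silylated salicylaldimine.
- The diene comes from an (E)-enone by methylenation. The enone comes from a Horner–Wadsworth–Emmons union (C1=C2) of a benzylated 2-oxopropylphosphonate (C2–C3 made by alkylation) with the benzodioxane aldehyde.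
- The benzodioxane aldehyde comes from 2,3-dihydroxy-5-methylbenzaldehyde and an (R)-epoxy tosylate made by Sharpless epoxidation of prenol. Epoxide opening with inversion sets the S centre.
- Ring order: dioxane ring first (step 3), cyclopentane ring last (step 11). Both benzene rings are bought.

Key step: step 11

Assumption: the sense of induction of the phosphoramidite on this new substrate class cannot be predicted, so the ligand antipode that delivers the 1R epimer is fixed in a first screen; the two C1 epimers are diastereomers because the dioxane centre is fixed as S.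

Step 1
Reactants: 1 3-methylbut-2-en-1-ol (prenol)
Product: 3 [(2R)-3,3-dimethyloxiran-2-yl]methyl 4-methylbenzenesulfonate, via epoxy alcohol 2 (not isolated)
Conditions: Ti(OiPr)4 (5 mol %), diisopropyl D-(−)-tartrate (6 mol %), t-BuOOH, 4 Å MS, CH2Cl2, −20 °C; then P(OMe)3; then Et3N, DMAP (cat.), TsCl, −10 °C
Reagents that add atoms: tert-butyl hydroperoxide CC(C)(C)OO; 4-methylbenzenesulfonyl chloride Cc1ccc(cc1)S(=O)(=O)Cl
Why: Sharpless asymmetric epoxidation, in which the titanium complex of the D-(−)-tartrate delivers oxygen to the alkene face that makes the epoxide CH carbon R, followed by sulfonylation in the same flask so that the small, water-soluble epoxy alcohol need not be isolated.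

Step 2
Reactants: 4 2-hydroxy-3-methoxy-5-methylbenzaldehyde
Product: 5 2,3-dihydroxy-5-methylbenzaldehyde
Conditions: BBr3 (1.5 equiv), CH2Cl2, −78 °C to 0 °C; then H2O
Reagents that add atoms: none
Why: Lewis-acid aryl methyl ether cleavage (BBr3 demethylation), helped by binding of boron to the neighbouring phenol oxygen, should free the catechol without harming the aldehyde.

Step 3
Reactants: 5 2,3-dihydroxy-5-methylbenzaldehyde; 3 [(2R)-3,3-dimethyloxiran-2-yl]methyl 4-methylbenzenesulfonate
Product: 7 (3S)-3-(2-hydroxypropan-2-yl)-7-methyl-2,3-dihydro-1,4-benzodioxine-5-carbaldehyde, via epoxy ether 6 (not isolated)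
Conditions: NaH (2.1 equiv), DMSO, rt; then 3, rt to 60 °C; then 1 M HCl
Reagents that add atoms: none
Why: Williamson etherification followed by 6-exo-tet epoxide opening; in the dianion the C3 phenoxide, which the formyl group does not stabilise, is the stronger nucleophile and displaces the primary tosylate, and the C2 phenoxide then attacks the secondary epoxide carbon with inversion (R to S), the tertiary carbon and the 7-endo path being disfavoured under basic conditions.

Step 4
Reactants: 8 5-(chloromethyl)-2-hydroxybenzaldehyde
Product: 9 2-{[tert-butyl(dimethyl)silyl]oxy}-5-(chloromethyl)benzaldehyde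
Conditions: TBSOTf (1.1 equiv), 2,6-lutidine (1.3 equiv), CH2Cl2, 0 °C
Reagents that add atoms: tert-butyldimethylsilyl trifluoromethanesulfonate CC(C)(C)[Si](C)(C)OS(=O)(=O)C(F)(F)F
Why: Phenol silylation with a silyl triflate, using a hindered non-nucleophilic base because imidazole or triethylamine would be alkylated by the very reactive para-oxybenzylic chloride.

Step 5
Reactants: 9 2-{[tert-butyl(dimethyl)silyl]oxy}-5-(chloromethyl)benzaldehyde
Product: 10 tert-butyl[4-(chloromethyl)-2-(1,3-dioxolan-2-yl)phenoxy]dimethylsilane
Conditions: TMSOCH2CH2OTMS (1.3 equiv), TMSOTf (5 mol %), CH2Cl2, −78 °C to −30 °C; then pyridine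
Reagents that add atoms: 1,2-bis(trimethylsilyloxy)ethane C[Si](C)(C)OCCO[Si](C)(C)C
Why: Noyori acetalisation is aprotic and cold, so the dioxolane needed to mask this aldehyde through steps 6 to 8 should form without the alcohol solvent that would solvolyse the benzylic chloride.

Step 6
Reactants: 10 tert-butyl[4-(chloromethyl)-2-(1,3-dioxolan-2-yl)phenoxy]dimethylsilane; 11 diethyl (2-oxopropyl)phosphonate
Product: 12 diethyl [1-(4-{[tert-butyl(dimethyl)silyl]oxy}-3-(1,3-dioxolan-2-yl)phenyl)-3-oxobutan-2-yl]phosphonate (racemic)
Conditions: 11 (1.3 equiv), NaH (1.2 equiv), THF, 0 °C; then 10, NaI (10 mol %), rt to 45 °C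
Reagents that add atoms: none
Why: SN2 C-alkylation of the stabilised β-ketophosphonate anion at the carbon between P and C=O, with iodide catalysis and all NaH consumed beforehand so that the aryl silyl ether is spared; the new centre is racemic and is erased in step 7.

Step 7
Reactants: 12 the benzylated β-ketophosphonate; 7 the (3S)-benzodioxane aldehyde
Product: 13 (E)-3-{[4-{[tert-butyl(dimethyl)silyl]oxy}-3-(1,3-dioxolan-2-yl)phenyl]methyl}-4-[(3S)-3-(2-hydroxypropan-2-yl)-7-methyl-2,3-dihydro-1,4-benzodioxin-5-yl]but-3-en-2-one
Conditions: 12 (1.2 equiv), NaH (1.15 equiv), THF, 0 °C; then 7, 0 °C to reflux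
Reagents that add atoms: none
Why: Horner–Wadsworth–Emmons olefination in which 7 offers the only free aldehyde, reversible addition should favour the alkene with aryl trans to acetyl (E), and the tertiary alcohol is far too weak an acid to quench the phosphonate anion.

Step 8
Reactants: 13 the (E)-enone
Product: 14 the (E)-diene acetal, 2-[(3S)-5-{(1E)-2-{[4-{[tert-butyl(dimethyl)silyl]oxy}-3-(1,3-dioxolan-2-yl)phenyl]methyl}-3-methylbuta-1,3-dienyl}-7-methyl-2,3-dihydro-1,4-benzodioxin-3-yl]propan-2-ol
Conditions: MePPh3Br (3.2 equiv), n-BuLi (3.0 equiv), THF, 0 °C; then 13, 0 °C to rt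
Reagents that add atoms: methyltriphenylphosphonium bromide C[P+](c1ccccc1)(c1ccccc1)c1ccccc1.[Br-]
Why: Wittig methylenation, since a non-stabilised ylide adds 1,2 to the enone to give the 1,3-diene, the excess ylide covers the free tertiary alcohol, and dioxolane and aryl silyl ether tolerate the reagent.

Step 9
Reactants: 14 the (E)-diene acetal
Product: 15 2-{[tert-butyl(dimethyl)silyl]oxy}-5-{(2E)-2-{[(3S)-3-(2-hydroxypropan-2-yl)-7-methyl-2,3-dihydro-1,4-benzodioxin-5-yl]methylidene}-3-methylbut-3-enyl}benzaldehyde
Conditions: PPTS (20 mol %), acetone–H2O (10:1), 40 °C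
Reagents that add atoms: water O
Why: Acetal hydrolysis, in which the electron-rich aryl dioxolane opens easily through its stabilised oxocarbenium ion, while pyridinium tosylate is too weak an acid to protonate the aryl diene, ionise the tertiary alcohol or cleave the aryl silyl ether.

Step 10
Reactants: 15 the dienyl aldehyde
Product: 16 N-benzyl (E)-aldimine of 15
Conditions: BnNH2 (1.0 equiv), 4 Å MS, toluene, rt; filtered under argon and used without chromatography
Reagents that add atoms: benzylamine NCc1ccccc1
Why: Imine condensation gives the E aldimine, and the silyl ether both removes the O–H···N hydrogen bond that would hold the nitrogen away from C7a and, by bulk and dipole repulsion, turns the nitrogen lone pair toward the C7a–H side.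

Step 11
Reactants: 16 the dienyl N-benzyl aldimine
Product: 17 N-benzyl imine of O-TBS Diaporindene G, (1R) at the indane and (3S) at the dioxane
Conditions: [RhCl(coe)2]2 (5 mol %; coe = cyclooctene), BINOL-derived N,N-bis(1-phenylethyl)phosphoramidite (15 mol %; the diastereomer with its axis unlike both carbon centres, in the enantiomeric series that gives the 1R product), toluene, 75 °C, argon
Reagents that add atoms: none
Why: Proposed new method: the imine nitrogen binds monovalent rhodium and places it at the only free ortho C–H bond (C7a–H, since C6 carries the silyloxy group), oxidative addition gives a five-membered aryl(hydrido) chelate of trivalent rhodium, the hydride migrates to the unsubstituted terminal CH2 of the tethered diene, and the resulting allylrhodium spans the dimethyl carbon, C2 and C1. The closest known reaction type is the rhodium/phosphoramidite-catalysed, imine-directed enantioselective intramolecular hydroarylation of alkenes tethered meta to the imine; the 1,3-diene acceptor and the 1,4 outcome are what is new. The cyclopentane closes by aryl–C1 reductive elimination from the six-membered rhodacycle Rh–C7a–C3a–C3–C2–C1, formally a 5-endo closure, which a hydride-first sequence allows although a carbometalation would not. C1 is set in this elimination: the allyl faces can interconvert by sigma–pi–sigma shifts, so the chiral phosphoramidite decides which face couples (R is wanted), and the remote S centre only makes one ligand antipode matched and the other mismatched. Three selectivities are needed: hydride to CH2 rather than to C2 (secured by the open terminus and the stabilised allyl that results), coupling at C1 rather than at the dimethyl terminus (both ends would close a five-membered ring, but a tertiary sigma-bound rhodium beside the chelated aryl and a new quaternary carbon are much more crowded than the secondary benzylic alternative), and no later alkene migration (the tetrasubstituted product alkene resists reinsertion into rhodium hydride).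

Step 12
Reactants: 17 the cyclised N-benzyl imine
Product: 18 O-TBS Diaporindene G, (1R)-6-{[tert-butyl(dimethyl)silyl]oxy}-1-[(3S)-3-(2-hydroxypropan-2-yl)-7-methyl-2,3-dihydro-1,4-benzodioxin-5-yl]-2-(propan-2-ylidene)indane-7-carbaldehyde
Conditions: AcOH–H2O–THF (1:1:4), rt
Reagents that add atoms: water O
Why: Imine hydrolysis in weak aqueous acid returns the directing group to the aldehyde of the target under conditions too mild to move the exocyclic alkene into the ring or to ionise at C1.

Step 13
Reactants: 18 O-TBS Diaporindene G
Product: 19 Diaporindene G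
Conditions: TBAF (1.1 equiv), AcOH (1.1 equiv), THF, 0 °C
Reagents that add atoms: none
Why: Fluoride desilylation of an aryl silyl ether activated by the ortho formyl group, buffered with acetic acid so that neither fluoride nor phenoxide removes the acidic doubly benzylic, allylic C1–H, which keeps the C1 configuration and the alkene position.

**Compound list**
1 | 3-methylbut-2-en-1-ol | CC(C)=CCO | starting material
2 | [(2R)-3,3-dimethyloxiran-2-yl]methanol | OC[C@H]1OC1(C)C | intermediate
3 | [(2R)-3,3-dimethyloxiran-2-yl]methyl 4-methylbenzenesulfonate | Cc1ccc(cc1)S(=O)(=O)OC[C@H]1OC1(C)C | intermediate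
4 | 2-hydroxy-3-methoxy-5-methylbenzaldehyde | COc1cc(C)cc(C=O)c1O | starting material
5 | 2,3-dihydroxy-5-methylbenzaldehyde | Cc1cc(O)c(O)c(C=O)c1 | intermediate
6 | 3-{[(2R)-3,3-dimethyloxiran-2-yl]methoxy}-2-hydroxy-5-methylbenzaldehyde (present as its sodium phenoxide) | Cc1cc(C=O)c(O)c(OC[C@H]2OC2(C)C)c1 | intermediate
7 | (3S)-3-(2-hydroxypropan-2-yl)-7-methyl-2,3-dihydro-1,4-benzodioxine-5-carbaldehyde | O=Cc1cc(C)cc2c1O[C@H](C(C)(C)O)CO2 | intermediate
8 | 5-(chloromethyl)-2-hydroxybenzaldehyde | O=Cc1cc(CCl)ccc1O | starting material
9 | 2-{[tert-butyl(dimethyl)silyl]oxy}-5-(chloromethyl)benzaldehyde | O=Cc1cc(CCl)ccc1O[Si](C)(C)C(C)(C)C | intermediate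
10 | tert-butyl[4-(chloromethyl)-2-(1,3-dioxolan-2-yl)phenoxy]dimethylsilane | ClCc1ccc(O[Si](C)(C)C(C)(C)C)c(C2OCCO2)c1 | intermediate
11 | diethyl (2-oxopropyl)phosphonate | CCOP(=O)(CC(C)=O)OCC | starting material
12 | diethyl [1-(4-{[tert-butyl(dimethyl)silyl]oxy}-3-(1,3-dioxolan-2-yl)phenyl)-3-oxobutan-2-yl]phosphonate (racemic) | CCOP(=O)(OCC)C(Cc1ccc(O[Si](C)(C)C(C)(C)C)c(C2OCCO2)c1)C(C)=O | intermediate
13 | (E)-enone with dioxolane and TBS ether, (3S) | CC(=O)/C(Cc1ccc(O[Si](C)(C)C(C)(C)C)c(C2OCCO2)c1)=C/c1cc(C)cc2c1O[C@H](C(C)(C)O)CO2 | intermediate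
14 | (E)-diene with dioxolane and TBS ether, (3S) | C=C(C)/C(Cc1ccc(O[Si](C)(C)C(C)(C)C)c(C2OCCO2)c1)=C/c1cc(C)cc2c1O[C@H](C(C)(C)O)CO2 | intermediate
15 | (E)-dienyl O-TBS salicylaldehyde, (3S) | C=C(C)/C(Cc1ccc(O[Si](C)(C)C(C)(C)C)c(C=O)c1)=C/c1cc(C)cc2c1O[C@H](C(C)(C)O)CO2 | intermediate
16 | N-benzyl (E)-aldimine of 15 (key-step precursor) | C=C(C)/C(Cc1ccc(O[Si](C)(C)C(C)(C)C)c(/C=N/Cc2ccccc2)c1)=C/c1cc(C)cc2c1O[C@H](C(C)(C)O)CO2 | intermediate
17 | N-benzyl imine of O-TBS Diaporindene G, (1R,3'S) (key-step product) | CC(C)=C1Cc2ccc(O[Si](C)(C)C(C)(C)C)c(/C=N/Cc3ccccc3)c2[C@@H]1c1cc(C)cc2c1O[C@H](C(C)(C)O)CO2 | intermediate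
18 | O-TBS Diaporindene G, (1R,3'S) | CC(C)=C1Cc2ccc(O[Si](C)(C)C(C)(C)C)c(C=O)c2[C@@H]1c1cc(C)cc2c1O[C@H](C(C)(C)O)CO2 | intermediate
19 | Diaporindene G, (1R,3'S) | CC(C)=C1Cc2ccc(O)c(C=O)c2[C@@H]1c1cc(C)cc2c1O[C@H](C(C)(C)O)CO2 | target

**Step count**
- Total steps: 13.
- Longest linear sequence: 10 (steps 4 to 13, from 8).

**Steps most likely to fail**

1. Step 11.
- What may go wrong: the diene may bind rhodium as a chelating four-electron ligand and stall turnover. The hydride may go to C2 instead of the terminal CH2. The allyl may couple at its dimethyl end, which would keep the styrene conjugation. The ligand may discriminate poorly between the two allyl faces.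
- Fallback, known chemistry only, from 13 back to 18. The acetal of 13 is hydrolysed at the acid-stable enone stage (PPTS, wet acetone) to give keto aldehyde F1. One equivalent of benzylamine over 4 Å MS condenses selectively with the aldehyde to give keto aldimine F2. [RhCl(coe)2]2 and the same phosphoramidite, of the handedness required here for the 1R product, then carry out the established 1,2-hydroarylation of a tethered trisubstituted alkene (C7a to C1, H to C2). This gives 2-acetyl-1-arylindane imine F3, whose C2 configuration is left open because it is erased later. Ph3P=CH2 in THF at 0 °C methylenates the ketone while the aldimine masks the formyl group, giving 2-isopropenylindane imine F4. AcOH–H2O–THF frees 2-isopropenylindane aldehyde F5. A cobalt-hydride hydrogen-atom-transfer isomerisation then moves the 1,1-disubstituted alkene into the tetrasubstituted exocyclic position without touching C1, which gives 18. Its conditions are Co(salen)Cl (salen = N,N'-bis(3,5-di-tert-butylsalicylidene)cyclohexane-1,2-diaminate, trivalent cobalt), catalytic PhSiH3, benzene, rt.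

2. Step 7.
- What may go wrong: the fully substituted phosphonate carbanion may add too slowly to the ortho-alkoxy benzaldehyde, and the alkene geometry may erode on forcing.
- Fallback, from 7 and 10 back to 13: the benzyl group is attached by cross-coupling after a simple olefination. Aldehyde 7 reacts with 1-bromo-1-(triphenylphosphoranylidene)propan-2-one (CH2Cl2, rt) in a stabilised Wittig reaction. This places aryl trans to acetyl and gives (Z)-bromo enone F6. Chloride 10 is converted with Zn dust and LiCl in THF into benzylic zinc chloride F7. A Negishi coupling of the two (Pd(PPh3)4, THF, rt, excess zinc reagent to allow for the free alcohol) proceeds with retention of alkene geometry and gives 13.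

3. Step 8.
- What may go wrong: the basic ylide may enolise the hindered methyl ketone, and the alkoxide of the free tertiary alcohol may trigger loss or migration of the silyl group.
- Fallback, from 13 back to 14: the olefination is replaced by addition and elimination. MeLi with CeCl3 (THF, −78 °C, excess for the free alcohol) adds 1,2 to the ketone to give tertiary allylic alcohol F8. Catalytic PPTS in dry toluene over 4 Å MS at 50 °C ionises only this doubly activated allylic alcohol. Its only β-hydrogens are on the two methyl groups, so elimination can give only the isopropenyl diene 14. The side-chain tertiary alcohol, deactivated by the adjacent C–O bond, should stay intact.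

**Further compounds**
F1 | step 11 | (E)-keto aldehyde, 2-{[tert-butyl(dimethyl)silyl]oxy}-5-{(2E)-2-[(benzodioxinyl)methylidene]-3-oxobutyl}benzaldehyde, (3S) | CC(=O)/C(Cc1ccc(O[Si](C)(C)C(C)(C)C)c(C=O)c1)=C/c1cc(C)cc2c1O[C@H](C(C)(C)O)CO2
F2 | step 11 | keto aldimine, N-benzyl (E)-aldimine of F1 | CC(=O)/C(Cc1ccc(O[Si](C)(C)C(C)(C)C)c(/C=N/Cc2ccccc2)c1)=C/c1cc(C)cc2c1O[C@H](C(C)(C)O)CO2
F3 | step 11 | 2-acetyl-1-arylindane imine, (1R), C2 left open | CC(=O)C1Cc2ccc(O[Si](C)(C)C(C)(C)C)c(/C=N/Cc3ccccc3)c2[C@@H]1c1cc(C)cc2c1O[C@H](C(C)(C)O)CO2
F4 | step 11 | 2-isopropenylindane imine, (1R), C2 left open | C=C(C)C1Cc2ccc(O[Si](C)(C)C(C)(C)C)c(/C=N/Cc3ccccc3)c2[C@@H]1c1cc(C)cc2c1O[C@H](C(C)(C)O)CO2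
F5 | step 11 | 2-isopropenylindane aldehyde, (1R), C2 left open | C=C(C)C1Cc2ccc(O[Si](C)(C)C(C)(C)C)c(C=O)c2[C@@H]1c1cc(C)cc2c1O[C@H](C(C)(C)O)CO2
F6 | step 7 | (Z)-bromo enone, (Z)-3-bromo-4-[(3S)-3-(2-hydroxypropan-2-yl)-7-methyl-2,3-dihydro-1,4-benzodioxin-5-yl]but-3-en-2-one | CC(=O)/C(Br)=C/c1cc(C)cc2c1O[C@H](C(C)(C)O)CO2
F7 | step 7 | benzylic zinc chloride derived from 10 | Cl[Zn]Cc1ccc(O[Si](C)(C)C(C)(C)C)c(C2OCCO2)c1
F8 | step 8 | tertiary allylic alcohol, (E)-3-benzyl-4-aryl-2-methylbut-3-en-2-ol derived from 13 | CC(C)(O)/C(Cc1ccc(O[Si](C)(C)C(C)(C)C)c(C2OCCO2)c1)=C/c1cc(C)cc2c1O[C@H](C(C)(C)O)CO2
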